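The target is a centrosymmetric α-truxillic cyclobutane carrying two N-acyl 5,6-dihydropyridin-2(1H)-one rings (lactam numbering N1, C2=O, C3=C4, C5H2, C6H2). Each lactam ring is taken apart as a formal [4+2] adduct of the chain C6–N1–C2–C3, held as an acyclic N-acetyl-N-methoxymethyl imide (latent N-acyliminium carbon C6, latent enol carbon C3), and the two carbons C4–C5 of ethyl vinyl ether. One silyl triflate cascade on the bis-imide joins C5 to C6 and C3 to C4 in both rings; loss of ethanol then leaves C3=C4 conjugated to C2=O. The cyclobutane and its four stereocentres come from head-to-tail solid-state photodimerisation of (E)-3,4-dimethoxycinnamic acid.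

Key step: step 4

Remark on the chemistry: the stereodescriptors of the target define the achiral, centrosymmetric 1α,2α,3β,4β (α-truxillic) isomer, so only relative configuration has to be controlled; 1, 3 and 8 are taken as commercial.

Step 1
Reactants: 1 (E)-3,4-dimethoxycinnamic acid (two molecules)
Product: 2 (1α,2α,3β,4β)-2,4-bis(3,4-dimethoxyphenyl)cyclobutane-1,3-dicarboxylic acid (carboxyls trans to each other, aryls trans to each other)
Conditions: hν (medium-pressure Hg lamp, Pyrex), finely ground crystals of 1 suspended in water, 23 °C
Reagents that add atoms: none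
Why: Topochemical [2+2] photocycloaddition in the head-to-tail (α-type) crystal packing, where the E geometry of each monomer fixes the two trans aryl/carboxyl relationships and the inversion-related stacking of the reacting pair fixes the two cis relationships across the new bonds, so all four stereocentres are set as the achiral α-truxillic isomer.

Step 2
Reactants: 3 N-(hydroxymethyl)acetamide
Product: 4 N-(methoxymethyl)acetamide
Conditions: MeOH (solvent), p-TsOH·H2O (cat.), 23 °C; NaHCO3, then distillation
Reagents that add atoms: methanol CO
Why: Acid-catalysed etherification of an N-methylol amide through a transient N-acyliminium ion that is trapped by the large excess of methanol; no stereocentre is involved.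

Step 3
Reactants: 2 (1α,2α,3β,4β)-2,4-bis(3,4-dimethoxyphenyl)cyclobutane-1,3-dicarboxylic acid; 4 N-(methoxymethyl)acetamide (two molecules)
Product: 7 (1α,2α,3β,4β)-N1,N3-diacetyl-2,4-bis(3,4-dimethoxyphenyl)-N1,N3-bis(methoxymethyl)cyclobutane-1,3-dicarboxamide, via bis(acid chloride) 5 (not isolated), via lithium N-(methoxymethyl)acetamidate 6 (not isolated)
Conditions: (COCl)2 (2.5 equiv), DMF (cat.), CH2Cl2, 0 to 23 °C, evaporate; 4 (2.2 equiv), LiN(SiMe3)2 (2.1 equiv), THF, −78 °C, then added slowly to 5 in THF, −78 to 0 °C
Reagents that add atoms: none
Why: Acid chloride formation under Vilsmeier catalysis followed by twofold N-acylation, one lithium amidate per acid chloride group (imide synthesis), with the amidate added to the acid chloride at −78 °C so that acyl transfer should outrun α-deprotonation and the carboxyl-bearing cyclobutane stereocentres stay intact.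

Step 4
Reactants: 7 (1α,2α,3β,4β)-N1,N3-diacetyl-2,4-bis(3,4-dimethoxyphenyl)-N1,N3-bis(methoxymethyl)cyclobutane-1,3-dicarboxamide; 8 ethyl vinyl ether (two molecules)
Product: 10 1,1'-[(1α,2α,3β,4β)-2,4-bis(3,4-dimethoxyphenyl)cyclobutane-1,3-dicarbonyl]bis(5,6-dihydropyridin-2(1H)-one), via bis(4-ethoxypiperidin-2-one) 9 (not isolated)
Conditions: 8 (10 equiv), Me3SiOSO2CF3 (6 equiv), iPr2NEt (7 equiv), CH2Cl2 (0.02 M), single charge, −78 to 23 °C
Reagents that add atoms: none
Why: Proposed new method: Me3SiOSO2CF3 ionises each N–CH2–OMe group to an N,N-diacyliminium ion that is attacked at C6 by the CH2 terminus of one molecule of ethyl vinyl ether (C5–C6), the resulting oxocarbenium carbon C4 is captured by the silyl ketene N,O-acetal formed in situ from the N-acetyl group (C3–C4, giving 9), and silyl-assisted E1cB loss of ethanol under the same amine/silyl triflate conditions installs C3=C4. The closest known reaction types are the amidoalkylation of enol ethers by N-acyliminium ions, the one-flask enol silane formation/Mukaiyama addition to acetals, and the [4+2] cycloaddition of N-alkenyl iminium ions (cationic 2-azadienes) with alkenes, of which this is a stepwise variant. Each lactam ring closes in the C3–C4 event by a 6-(enolendo)-exo-trig attack on the oxocarbenium ion. No stereocentre of the target is made (the ethoxy-bearing carbons of 9 are erased by the elimination), and the four cyclobutane centres should survive because soft enolisation is confined to the acetyl methyl groups, the hindered tertiary cyclobutyl C–H being slow to leave and its enol an exocyclic alkene on a four-membered ring. The step needs the vinyl ether to win the iminium ion against the cis-neighbouring dimethoxyphenyl ring and against the enol silane of another molecule, which its large excess and higher π-nucleophilicity, the seven-membered size of the competing arylation and the strain of a four-membered C3-to-C6 closure should secure. The polarity of the vinyl ether fixes the regiochemistry, placing the ethoxy leaving group on C4, β to the lactam carbonyl, so that elimination can only give the conjugated C3=C4 alkene.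

Compound list
1 | (E)-3-(3,4-dimethoxyphenyl)prop-2-enoic acid | COc1ccc(/C=C/C(=O)O)cc1OC | starting material
2 | (1α,2α,3β,4β)-2,4-bis(3,4-dimethoxyphenyl)cyclobutane-1,3-dicarboxylic acid | COc1ccc([C@H]2[C@H](C(=O)O)[C@H](c3ccc(OC)c(OC)c3)[C@H]2C(=O)O)cc1OC | intermediate
3 | N-(hydroxymethyl)acetamide | CC(=O)NCO | starting material
4 | N-(methoxymethyl)acetamide | CC(=O)NCOC | intermediate
5 | (1α,2α,3β,4β)-2,4-bis(3,4-dimethoxyphenyl)cyclobutane-1,3-dicarbonyl dichloride | COc1ccc([C@H]2[C@H](C(=O)Cl)[C@H](c3ccc(OC)c(OC)c3)[C@H]2C(=O)Cl)cc1OC | intermediate
6 | lithium N-(methoxymethyl)acetamidate | CC(=O)[N-]COC.[Li+] | intermediate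
7 | (1α,2α,3β,4β)-N1,N3-diacetyl-2,4-bis(3,4-dimethoxyphenyl)-N1,N3-bis(methoxymethyl)cyclobutane-1,3-dicarboxamide | COc1ccc([C@H]2[C@H](C(=O)N(COC)C(C)=O)[C@H](c3ccc(OC)c(OC)c3)[C@H]2C(=O)N(COC)C(C)=O)cc1OC | intermediate
8 | ethyl vinyl ether (ethoxyethene) | C=COCC | starting material
9 | 1,1'-[(1α,2α,3β,4β)-2,4-bis(3,4-dimethoxyphenyl)cyclobutane-1,3-dicarbonyl]bis(4-ethoxypiperidin-2-one), mixture of epimers at the two ethoxy-bearing carbons | COc1ccc([C@H]2[C@H](C(=O)N3CCC(OCC)CC3=O)[C@H](c3ccc(OC)c(OC)c3)[C@H]2C(=O)N2CCC(OCC)CC2=O)cc1OC | intermediate
10 | 1,1'-[(1α,2α,3β,4β)-2,4-bis(3,4-dimethoxyphenyl)cyclobutane-1,3-dicarbonyl]bis(5,6-dihydropyridin-2(1H)-one) | COc1ccc([C@H]2[C@H](C(=O)N3CCC=CC3=O)[C@H](c3ccc(OC)c(OC)c3)[C@H]2C(=O)N2CCC=CC2=O)cc1OC | target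

Total step count: 4
Longest linear sequence: 3 steps (steps 1, 3 and 4)

Steps most likely to fail

Step 4 (proposed new method). The iminium ion may be intercepted by the neighbouring dimethoxyphenyl ring or by the enol silane of a second molecule before the vinyl ether reaches it. The vinyl ether may oligomerise cationically. The sequence may stall after the first C–C bond if the oxocarbenium ion is deprotonated to an enol ether. Over-silylation of the product to a dienol ether could lead to reprotonation out of conjugation, and the Lewis acid could open the aryl/acyl-substituted cyclobutane. The fallback uses known chemistry and gives up building the rings on the core. It sets out from 5, generated from 2 exactly as in step 3, and comes back to the route at 10. Commercial 5,6-dihydropyridin-2(1H)-one (O=C1NCCC=C1, two equivalents) is deprotonated with LiN(SiMe3)2 in THF at −78 °C to lithium 2-oxo-5,6-dihydropyridin-1(2H)-ide F1, two molecules of which are N-acylated by the two acid chloride groups of 5 (standard imide formation from a metalated lactam and an acid chloride) to give 10 directly.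

Step 3. The basic amidate may deprotonate the acid chloride at its α-carbon (ketene formation), scrambling the carboxyl-bearing cyclobutane centres. The amidate may also expel methoxide, and the product imide may be enolised and C-acylated. The fallback sets out from 5 and comes back at 7. Neutral acylation of commercial N-(trimethylsilyl)acetamide (CC(=O)N[Si](C)(C)C, two equivalents) by 5 in CH2Cl2 at 23–40 °C, with loss of Me3SiCl, should give (1α,2α,3β,4β)-N1,N3-diacetyl-2,4-bis(3,4-dimethoxyphenyl)cyclobutane-1,3-dicarboxamide F2. Its two acidic imide N–H groups are then alkylated with chloromethyl methyl ether (COCCl, two equivalents) and iPr2NEt in CH2Cl2 to give 7. This avoids both 4 and any strong base.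

Step 1. The crystal form at hand may not stack head-to-tail within reacting distance, or the lattice may lose order part-way, so that conversion stalls and E/Z isomerisation takes over. The fallback sets out from 1 and comes back at 2. Fischer esterification (MeOH, H2SO4 cat., reflux) gives methyl (E)-3-(3,4-dimethoxyphenyl)prop-2-enoate F3. Irradiation of its BF3·OEt2 complex in CH2Cl2 (Lewis-acid-mediated solution photodimerisation of cinnamate esters, expected to favour the head-to-tail α-truxillate) should give dimethyl (1α,2α,3β,4β)-2,4-bis(3,4-dimethoxyphenyl)cyclobutane-1,3-dicarboxylate F4. Saponification with LiOH in THF/H2O at 23 °C and acidification returns 2.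

Further compounds
F1 | step 4 | lithium 2-oxo-5,6-dihydropyridin-1(2H)-ide | [Li+].O=C1C=CCC[N-]1
F2 | step 3 | (1α,2α,3β,4β)-N1,N3-diacetyl-2,4-bis(3,4-dimethoxyphenyl)cyclobutane-1,3-dicarboxamide | COc1ccc([C@H]2[C@H](C(=O)NC(C)=O)[C@H](c3ccc(OC)c(OC)c3)[C@H]2C(=O)NC(C)=O)cc1OC
F3 | step 1 | methyl (E)-3-(3,4-dimethoxyphenyl)prop-2-enoate | COC(=O)/C=C/c1ccc(OC)c(OC)c1
F4 | step 1 | dimethyl (1α,2α,3β,4β)-2,4-bis(3,4-dimethoxyphenyl)cyclobutane-1,3-dicarboxylate | COc1ccc([C@H]2[C@H](C(=O)OC)[C@H](c3ccc(OC)c(OC)c3)[C@H]2C(=O)OC)cc1OC
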